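The target is read as a carbocyclic heptulose. Its carbinol centres C2, C3 and C4 and its two benzoates coincide with C4, C3, C2, O-3 and O-6 of D-mannose. Everything rests on disconnecting the tertiary α-ketol bond C1(OH)(CH2OBz)–C6(=O) of the cyclohexanone ring, which joins two carbons that are both carbonyl electrophiles. An N-heterocyclic-carbene-catalysed intramolecular crossed benzoin reverses the polarity of an aldehyde carbon (future C6) and adds it to a ketone (future C1). One operation closes the carbocycle, sets the quaternary carbinol and delivers the ketone at its final oxidation level. The precursor is an acyclic 2-deoxy-D-lyxo-heptos-6-ulose carrying both benzoates and two silyl ethers.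

Key step: step 7

Remark (numbering and abbreviations): the ring atoms of the target are C1 = C(OH)(CH2OBz), C2 = CHOH, C3 = CHOBz, C4 = CHOH, C5 = CH2, C6 = C=O. Bz = benzoyl, TBS = tert-butyldimethylsilyl.
Remark (precatalyst of step 7, called T): 2-(pentafluorophenyl)-6,7-dihydro-5H-pyrrolo[2,1-c][1,2,4]triazol-2-ium tetrafluoroborate, Fc1c(F)c(F)c(F)c(F)c1-[n+]1cn2CCCc2n1.F[B-](F)(F)F
Assumption: benzyl α-D-mannopyranoside is taken as a purchasable glycoside.

Step 1
Reactants: 1 benzyl α-D-mannopyranoside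
Product: 2 benzyl 3,6-di-O-benzoyl-α-D-mannopyranoside
Conditions: BzCl (2.3 equiv), iPr2NEt, Fe(acac)3 (10 mol %), MeCN, rt
Reagents that add atoms: benzoyl chloride, O=C(Cl)c1ccccc1
Why: Chelation-directed regioselective O-acylation: the primary O-6 is intrinsically the most reactive hydroxyl and binding of the cis-2,3-diol to Fe(acac)3 activates its equatorial O-3, so both benzoates of the target are placed at once and no stereocentre is touched.

Step 2
Reactants: 2 benzyl 3,6-di-O-benzoyl-α-D-mannopyranoside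
Product: 3 benzyl 3,6-di-O-benzoyl-2,4-bis-O-TBS-α-D-mannopyranoside
Conditions: TBSOTf (3 equiv), 2,6-lutidine, CH2Cl2, 0 °C to rt
Reagents that add atoms: tert-butyldimethylsilyl triflate, CC(C)(C)[Si](C)(C)OS(=O)(=O)C(F)(F)F
Why: Silyl ether formation with a silyl triflate and a hindered pyridine base is fast enough for the axial O-2 and the flanked O-4 and too weakly basic to move the benzoates.

Step 3
Reactants: 3 benzyl 3,6-di-O-benzoyl-2,4-bis-O-TBS-α-D-mannopyranoside
Product: 4 3,6-di-O-benzoyl-2,4-bis-O-TBS-D-mannopyranose (lactol, anomeric mixture)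
Conditions: H2 (1 atm), Pd(OH)2/C, EtOAc, rt
Reagents that add atoms: none
Why: Catalytic hydrogenolysis cleaves only the benzylic anomeric C–O bond, since benzoates and TBS ethers are inert to H2 over palladium in a non-protic solvent, and frees the lactol.

Step 4
Reactants: 4 3,6-di-O-benzoyl-2,4-bis-O-TBS-D-mannopyranose
Product: 6 4,7-di-O-benzoyl-3,5-bis-O-TBS-1,2-dideoxy-D-manno-hept-1-enitol (free 6-OH), via open-chain hydroxy aldehyde 5 (not isolated)
Conditions: RhCl(PPh3)3 (5 mol %), PPh3, TMSCHN2, iPrOH, THF, rt to 50 °C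
Reagents that add atoms: (trimethylsilyl)diazomethane, C[Si](C)(C)C=[N+]=[N-]
Why: Wittig methylenation of a pyranose lactol through its aldehyde tautomer 5, with Ph3P=CH2 formed slowly and salt-free from TMSCHN2, PPh3 and iPrOH under rhodium catalysis so that no alkoxide builds up that could shift benzoate or silyl groups; C1 of the sugar becomes the future ring CH2 and O-5 is set free as the future ketone oxygen.

Step 5
Reactants: 6 4,7-di-O-benzoyl-3,5-bis-O-TBS-1,2-dideoxy-D-manno-hept-1-enitol
Product: 8 4,7-di-O-benzoyl-3,5-bis-O-TBS-2-deoxy-D-manno-heptitol (1,6-diol), via bis-boryl adduct 7 (not isolated)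
Conditions: 9-BBN (3 equiv), THF, 0 °C to rt; then NaBO3·4H2O, THF/H2O, rt
Reagents that add atoms: sodium perborate tetrahydrate (source of the new oxygen), [Na+].[Na+].O[B-]1(O)OO[B-](O)(O)OO1; 9-BBN (its boron and carbons stay only in 7), B1C2CCCC1CCC2
Why: Anti-Markovnikov hydroboration–oxidation: the bulky 9-BBN puts boron on the terminal carbon and does not reduce benzoates (one further equivalent is taken up by the free hydroxyl), and perborate oxidises the C–B bond of 7 at nearly neutral pH, so no ester moves and no stereocentre is formed.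

Step 6
Reactants: 8 4,7-di-O-benzoyl-3,5-bis-O-TBS-2-deoxy-D-manno-heptitol
Product: 9 (3R,4R,5S)-4,7-di-O-benzoyl-3,5-bis-O-TBS-2-deoxy-D-lyxo-heptos-6-ulose (acyclic 1,6-keto aldehyde)
Conditions: Dess–Martin periodinane (3 equiv), CH2Cl2, 0 °C to rt
Reagents that add atoms: none
Why: Dess–Martin oxidation takes the primary alcohol to the aldehyde and the secondary one to the ketone in one base-free operation, which spares the β-silyloxy aldehyde and the α-stereocentre of the ketone, and the 1,6-distance of the two hydroxyls rules out lactol formation and over-oxidation.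

Step 7
Reactants: 9 (3R,4R,5S)-4,7-di-O-benzoyl-3,5-bis-O-TBS-2-deoxy-D-lyxo-heptos-6-ulose
Product: 11 [(1S,2S,3R,4R)-3-benzoyloxy-2,4-bis(TBSO)-1-hydroxy-6-oxocyclohexyl]methyl benzoate, via Breslow enaminol 10 (not isolated)
Conditions: T (20 mol %), iPr2NEt (20 mol %), 4 Å MS, CH2Cl2 (0.02 M), Ar, rt
Reagents that add atoms: none
Why: The carbene released from T adds to the unhindered aldehyde of 9 and a proton shift gives Breslow enaminol 10, in which the former aldehyde carbon (future C6) is nucleophilic; it attacks the ketone carbon (future C1), and proton transfer with loss of the carbene leaves the α-ketol 11 and closes the catalytic cycle. The closest known reaction type is the carbene-catalysed intramolecular crossed aldehyde–ketone benzoin cyclisation, established for 1,6-keto aldehydes and for sugar-derived dicarbonyl chains. The single ring is closed in the 6-exo-trig mode. The only new stereocentre, C1, is under substrate control: in a chair-like transition state that copies the chair of D-mannopyranose, C2-OTBS and C3-OBz are equatorial and C4-OTBS is axial, the C2–O bond lies anti to the incoming carbon (polar Felkin–Anh arrangement) and the CH2OBz arm takes the equatorial site, so the new OH should become axial and cis to C2-O, the sense generally seen when carbon nucleophiles close six-membered rings onto hexos-5-ulose ketones. The step needs chemoselectivity for the benzoin over aldol closure, over β-elimination of C3-OBz or C4-OTBS and over intermolecular homo-benzoin: only the aldehyde can form an enaminol, the ketone is activated by its two α-oxygen substituents, high dilution favours ring closure, and the acidic N-C6F5 triazolium works with a weak amine base in no more than catalytic amount.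

Step 8
Reactants: 11 [(1S,2S,3R,4R)-3-benzoyloxy-2,4-bis(TBSO)-1-hydroxy-6-oxocyclohexyl]methyl benzoate
Product: 12 [(1S,2S,3R,4R)-3-benzoyloxy-1,2,4-trihydroxy-6-oxocyclohexyl]methyl benzoate (CNP0127041.1)
Conditions: HF·pyridine, THF (plastic vessel), 0 °C to rt
Reagents that add atoms: none
Why: Fluoride-induced desilylation in an acidic medium removes both TBS ethers while avoiding the basic conditions under which the C3 benzoate would migrate or the β-hydroxy ketone would lose water, and no stereocentre is affected.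

Compound list
1 | benzyl α-D-mannopyranoside | OC[C@@H]1[C@@H](O)[C@H](O)[C@H](O)[C@@H](OCc2ccccc2)O1 | starting material
2 | benzyl 3,6-di-O-benzoyl-α-D-mannopyranoside | O=C(OC[C@@H]1[C@@H](O)[C@H](OC(=O)c2ccccc2)[C@H](O)[C@@H](OCc2ccccc2)O1)c1ccccc1 | intermediate
3 | benzyl 3,6-di-O-benzoyl-2,4-bis-O-TBS-α-D-mannopyranoside | O=C(OC[C@@H]1[C@@H](O[Si](C)(C)C(C)(C)C)[C@H](OC(=O)c2ccccc2)[C@H](O[Si](C)(C)C(C)(C)C)[C@@H](OCc2ccccc2)O1)c1ccccc1 | intermediate
4 | 3,6-di-O-benzoyl-2,4-bis-O-TBS-D-mannopyranose (anomeric mixture) | O=C(OC[C@@H]1[C@@H](O[Si](C)(C)C(C)(C)C)[C@H](OC(=O)c2ccccc2)[C@H](O[Si](C)(C)C(C)(C)C)C(O)O1)c1ccccc1 | intermediate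
5 | 3,6-di-O-benzoyl-2,4-bis-O-TBS-aldehydo-D-mannose (open-chain tautomer of 4, not isolated) | O=C(OC[C@@H](O)[C@@H](O[Si](C)(C)C(C)(C)C)[C@H](OC(=O)c1ccccc1)[C@H](O[Si](C)(C)C(C)(C)C)C=O)c1ccccc1 | intermediate
6 | 4,7-di-O-benzoyl-3,5-bis-O-TBS-1,2-dideoxy-D-manno-hept-1-enitol | O=C(OC[C@@H](O)[C@@H](O[Si](C)(C)C(C)(C)C)[C@H](OC(=O)c1ccccc1)[C@H](O[Si](C)(C)C(C)(C)C)C=C)c1ccccc1 | intermediate
7 | 1-C-(9-borabicyclo[3.3.1]nonan-9-yl) 6-O-(9-borabicyclo[3.3.1]nonan-9-yl) adduct of 6 (not isolated) | O=C(OC[C@@H](OB1C2CCCC1CCC2)[C@@H](O[Si](C)(C)C(C)(C)C)[C@H](OC(=O)c1ccccc1)[C@H](O[Si](C)(C)C(C)(C)C)CCB1C2CCCC1CCC2)c1ccccc1 | intermediate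
8 | 4,7-di-O-benzoyl-3,5-bis-O-TBS-2-deoxy-D-manno-heptitol | O=C(OC[C@@H](O)[C@@H](O[Si](C)(C)C(C)(C)C)[C@H](OC(=O)c1ccccc1)[C@H](O[Si](C)(C)C(C)(C)C)CCO)c1ccccc1 | intermediate
9 | (3R,4R,5S)-4,7-di-O-benzoyl-3,5-bis-O-TBS-2-deoxy-D-lyxo-heptos-6-ulose | O=C(OCC(=O)[C@@H](O[Si](C)(C)C(C)(C)C)[C@H](OC(=O)c1ccccc1)[C@H](O[Si](C)(C)C(C)(C)C)CC=O)c1ccccc1 | intermediate
10 | Breslow enaminol from 9 and the carbene of T (not isolated) | O=C(OCC(=O)[C@@H](O[Si](C)(C)C(C)(C)C)[C@H](OC(=O)c1ccccc1)[C@H](O[Si](C)(C)C(C)(C)C)CC(O)=C1N(c2c(F)c(F)c(F)c(F)c2F)N=C2CCCN12)c1ccccc1 | intermediate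
11 | [(1S,2S,3R,4R)-3-benzoyloxy-2,4-bis(TBSO)-1-hydroxy-6-oxocyclohexyl]methyl benzoate | O=C(OC[C@@]1(O)C(=O)C[C@@H](O[Si](C)(C)C(C)(C)C)[C@@H](OC(=O)c2ccccc2)[C@@H]1O[Si](C)(C)C(C)(C)C)c1ccccc1 | intermediate
12 | [(1S,2S,3R,4R)-3-benzoyloxy-1,2,4-trihydroxy-6-oxocyclohexyl]methyl benzoate (CNP0127041.1) | O=C(OC[C@@]1(O)C(=O)C[C@@H](O)[C@@H](OC(=O)c2ccccc2)[C@@H]1O)c1ccccc1 | target

Total step count: 8. Longest linear sequence: 8 (fully linear from 1).

Steps most likely to fail

Step 7. The facial selectivity at C1 may be poor. Base-induced loss of benzoic acid or an aldol closure may also outrun formation of the enaminol. Fallback: the same two carbons are joined as an alkene and oxidised afterwards.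
- It sets out from 9. Both carbonyl groups are methylenated (reagents of step 4, dioxane, 60 °C) to give (3R,4R,5R)-4-benzoyloxy-2-(benzoyloxymethyl)-3,5-bis(TBSO)octa-1,7-diene F1.
- Ring-closing metathesis with the second-generation Grubbs catalyst (CH2Cl2, reflux) should give [(4R,5R,6R)-5-benzoyloxy-4,6-bis(TBSO)cyclohex-1-en-1-yl]methyl benzoate F2.
- RuCl3-catalysed ketohydroxylation (KHSO5, NaHCO3, EtOAc/MeCN/H2O) can place only a tertiary OH at C1 and a ketone at C6. It should attack the face opposite to the axial C4 silyl ether, that is cis to C2-O.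
- The fallback comes back to the route at 11.

Step 4. Ring opening of the lactol may be slow, and benzoate or silyl groups may migrate to the liberated O-5 under the influence of the basic ylide. Fallback: no olefination; the extra carbon comes from CO under neutral radical conditions.
- It sets out from 4. Reduction with NaBH4 (THF/EtOH, 0 °C) gives 3,6-di-O-benzoyl-2,4-bis-O-TBS-D-mannitol F3.
- A primary-selective Appel-type iodination (I2, PPh3, imidazole, toluene) gives 3,6-di-O-benzoyl-2,4-bis-O-TBS-1-deoxy-1-iodo-D-mannitol F4.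
- Radical formylation (CO 80 atm, Bu3SnH, AIBN, benzene, 80 °C) gives 4,7-di-O-benzoyl-3,5-bis-O-TBS-2-deoxy-aldehydo-D-manno-heptose F5.
- Dess–Martin oxidation of the remaining secondary alcohol brings the fallback back to the route at 9.

Step 1. Over-benzoylation or competing acylation at O-2 may erode the regioselectivity. Fallback: the two acylations are separated, each under its own control element.
- It sets out from 1. 1-Benzoylimidazole with catalytic DBU (MeCN) acylates only the primary hydroxyl and gives benzyl 6-O-benzoyl-α-D-mannopyranoside F6.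
- BzCl, iPr2NEt and Ph2BOCH2CH2NH2 (10 mol %) then bind the cis-2,3-diol as a borinate and deliver the acyl group to the equatorial O-3.
- The fallback comes back to the route at 2.

Further compounds
F1 | step 7 | (3R,4R,5R)-4-benzoyloxy-2-(benzoyloxymethyl)-3,5-bis(TBSO)octa-1,7-diene | O=C(OCC(=C)[C@@H](O[Si](C)(C)C(C)(C)C)[C@H](OC(=O)c1ccccc1)[C@H](O[Si](C)(C)C(C)(C)C)CC=C)c1ccccc1
F2 | step 7 | [(4R,5R,6R)-5-benzoyloxy-4,6-bis(TBSO)cyclohex-1-en-1-yl]methyl benzoate | O=C(OCC1=CC[C@@H](O[Si](C)(C)C(C)(C)C)[C@@H](OC(=O)c2ccccc2)[C@@H]1O[Si](C)(C)C(C)(C)C)c1ccccc1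
F3 | step 4 | 3,6-di-O-benzoyl-2,4-bis-O-TBS-D-mannitol | O=C(OC[C@@H](O)[C@@H](O[Si](C)(C)C(C)(C)C)[C@H](OC(=O)c1ccccc1)[C@H](O[Si](C)(C)C(C)(C)C)CO)c1ccccc1
F4 | step 4 | 3,6-di-O-benzoyl-2,4-bis-O-TBS-1-deoxy-1-iodo-D-mannitol | O=C(OC[C@@H](O)[C@@H](O[Si](C)(C)C(C)(C)C)[C@H](OC(=O)c1ccccc1)[C@H](O[Si](C)(C)C(C)(C)C)CI)c1ccccc1
F5 | step 4 | 4,7-di-O-benzoyl-3,5-bis-O-TBS-2-deoxy-aldehydo-D-manno-heptose | O=C(OC[C@@H](O)[C@@H](O[Si](C)(C)C(C)(C)C)[C@H](OC(=O)c1ccccc1)[C@H](O[Si](C)(C)C(C)(C)C)CC=O)c1ccccc1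
F6 | step 1 | benzyl 6-O-benzoyl-α-D-mannopyranoside | O=C(OC[C@@H]1[C@@H](O)[C@H](O)[C@H](O)[C@@H](OCc2ccccc2)O1)c1ccccc1
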